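## The problem

The target 20 is a 5-deoxy proanthocyanidin dimer. An upper 2,3-cis flavan-3-ol unit (resorcinol ring A, pyran ring C, catechol ring B) is bonded through C4 to C6' of a lower (+)-catechin unit (phloroglucinol ring D, pyran ring F, catechol ring E). Five stereocentres must be right: C2' (R) and C3' (S) are those of (+)-catechin and can be bought, but they are too far from ring C to steer anything there, so C2 (R), C3 (R) and C4 (S) have to be controlled within the upper unit. These three are all-cis, with ring B, the C3 oxygen and ring D on one face of ring C; a cationic arylation at C4, the usual way to make an interflavan bond, would place the arene trans to the C3 oxygen and is therefore unsuitable. The C4–C6' bond joins a doubly benzylic methine to the more hindered and less nucleophilic of the two open positions of ring D, so C8' must be blocked or C6' specifically activated. Seven phenols (two catechols), the benzylic ether bonds O1–C2 and O1'–C2' and the electron-rich diarylmethine C4 exclude strong acid, oxidants and strong base on free phenols late in the route; all oxygens are therefore carried as benzyl ethers that fall in one neutral hydrogenolysis. The enabling feature is that C3 (oxygen-bearing) and C4 (bearing ring D and bonded to C4a of ring A) are neighbours: read as carbonyl carbons they are an ester carbon and a diaryl ketone carbon already tied together through O1 and C2. Reductive coupling of these two carbonyls closes ring C as a flat C3=C4 enol ether, after which the single stereocentre C2 can direct one syn addition of hydrogen that sets C3 and C4 together.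

## Retrosynthesis

**20 from 19.** The last disconnection removes protecting groups only: the nine O–benzyl bonds and the C8'–Br bond of 19. Benzyl ethers are preferred to silyl or acyl groups because they survive organomagnesium reagents, low-valent titanium and a homogeneous hydrogenation catalyst, and because one neutral hydrogenolysis frees every oxygen and removes the blocking bromine as well. The forward step must leave the benzylic C2–O1 and C2'–O1' bonds and the C4 methine intact.

**19 from 18.** The C3–H and C4–H bonds are cut, leading to the 3-benzyloxy-2H-chromene 18. The neighbouring cut, C4–C6' by arylation of a C4 cation, would deliver ring D trans to the C3 oxygen. A syn addition of hydrogen to a flat C3=C4 bond gives the 3,4-cis relation by necessity and needs only one facial choice, which C2 can make. Two of the three upper stereocentres disappear in 18. The forward step must hydrogenate a crowded tetrasubstituted enol ether on the face away from ring B without cleaving the enol benzyl group.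

**18 from 17.** Cutting C3=C4 gives keto ester 17: a diaryl ketone at the future C4 and a benzyl ester at the future C3, joined through O1 and C2.
- Cutting C4–C6' instead (aryl metal plus a C4 ketone) would require a configurationally fragile 3-oxygenated flavanone.
- Cutting at O1 would leave the congested tetrasubstituted alkene to be assembled intermolecularly.
- The C3–C4 cut makes the hindered bond intramolecularly, turns the ester alkoxy group into the protected C3 oxygen, and leaves C2 as the only stereocentre of the upper unit.

The forward reaction must couple ketone with ester faster than it reduces or dimerises the ketone, and must spare the C2–O1 bond and the C2 configuration.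

**17 from 11 and 16.** The O1–C2 bond is cut between the phenol oxygen of 2-hydroxybenzophenone 11 and the carbinol carbon of mandelate 16. Forming O1–C8a instead would need an aryl fluoride and a basic mandelate alkoxide, which invites racemisation; a phenol displacing an activated secondary alcohol is neutral and stereospecific. The cut divides the molecule into halves of similar size. The forward etherification must proceed with clean inversion, so 16 must be the (S)-alcohol.

**16 from 15, and 15 from 12 and 13.** The C–H bond at the carbinol carbon is cut to give aryl glyoxylate 15, and the aryl–carbonyl bond of 15 is cut to give aryl bromide 12 (as its Grignard reagent 14) and dibenzyl oxalate 13. An enantioselective ketone reduction is shorter than resolving a racemic mandelate, and the oxalate brings the benzyl ester in directly. The forward steps must stop at mono-addition to 13 and reduce the keto group with high enantioselectivity.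

**11 from 10, 9, and from 5 with 7.** The phenol of 11 is unmasked from methoxymethyl ether 10. The ketone of 10 comes from benzhydrol 9. The aryl–carbinol bond of 9 (the future C4–C6' bond) is cut to give aldehyde 7 and the catechin C6 Grignard reagent 8, made from iodide 5. A Friedel–Crafts acylation at C6 would expose benzyl ethers to strong Lewis acid; the organometallic addition is regiospecific because the metal sits where the iodine was. The forward step must exchange iodine for magnesium in the presence of the C8 bromine.

**5 from 4, 3, 2 and 1; 7 from 6.** The C6–I and C8–Br bonds and the five O–benzyl bonds are cut back to (+)-catechin 1. Bromination first fills the more reactive C8, so the later iodination can only occur at C6. Aldehyde 7 is the methoxymethyl ether of purchased 6. These are standard protecting-group and halogenation steps; they must not disturb C2 and C3 of catechin.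

## Roads not taken

**Alternative 1:** The cut lies in the lower unit, at O1'–C2' and C3'–C4' of ring F.
- Forward step: ortho-hydroxybenzyl alcohol A2, which already carries the finished upper unit on ring D, would be dehydrated by a chiral phosphoric acid to the ring D ortho-quinone methide. This heterodiene would add the (E)-styrenyl pinacol boronate A3 to give the trans-2'-aryl-3'-boryl flavan A1. Oxidation of the C–B bond with retention and debenzylation would then give 20.
- Merits: two bonds, one ring and two stereocentres in one catalytic step; no blocking halogen, because the 4→6 connectivity is fixed by which phenol of A2 is free; free choice of the lower aryl group.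
- Weak points: it builds what can be bought, since rings D, F and E with both stereocentres are (+)-catechin 1. The hard part, the all-cis upper unit and its bond to ring D, must already be present in A2 and is not addressed by the cut. An alkenyl boronate is an electronically poor partner for an electrophilic quinone methide. The catalyst must set two centres in the presence of three existing ones, so a mismatched pairing cannot be excluded.
- Comparison: Alternative 1 is the better route to analogues with an unnatural lower unit. The chosen plan sets against this that it spends no step on ring F and puts all its risk where the real problem lies, in ring C.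

**Alternative 2:** The cut is O1–C8a.
- Forward step: in open-chain precursor A5 the free C2 hydroxyl would add, under acid, to the β-carbon (the future C8a) of a 4-methoxycyclohexa-2,5-dienone. Loss of methanol would rearomatise ring A and close ring C to give A4, the all-cis dimer with a free C7 hydroxyl and all other oxygens benzylated; hydrogenolysis would then give 20.
- Merits: the closure is redox-neutral and touches no stereocentre, so C2 is retained; no crowded alkene has to be hydrogenated. In this respect it is better than the chosen plan, which stakes C3 and C4 on one difficult hydrogenation.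
- Weak points: all three contiguous stereocentres, including the diarylmethine C4 attached to a quaternary dienone carbon, must be set in an open chain with no ring to relay from. The dienone must be made by oxidative dearomatisation in a molecule full of electron-rich benzyloxyarenes. Under the acid needed for closure, a 4,4-disubstituted dienone can undergo dienone–phenol rearrangement with migration of the benzylic side chain.
- Comparison: the chosen plan sets against the gentler ring closure that C2 is bought in as a mandelate, that only one further stereo-defining event is needed, and that 17 is assembled from two halves in one etherification.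

**Alternative 3:** The cuts are C4–C4a and O1–C2.
- Forward step: a rhodium-catalysed conjugate arylation (chiral diene ligand) would add 2-hydroxyarylboronic acid A8 to the β-carbon of enone A7. The phenol would then condense with the ketone to give the 2,4-diaryl-4H-chromene A6, with C4 set by the catalyst.
- Merits: C4 comes under direct catalyst control rather than substrate relay, the assembly is convergent, and the C2=C3 bond of A6 is only trisubstituted. On the question of C4 this road is stronger than the chosen one.
- Weak points: the β-carbon of A7 carries the doubly ortho-substituted ring D, a hindered and electron-rich position for aryl–rhodium insertion. A8 is prone to protodeboronation. From A6, hydrogen at C2 and oxygen at C3 must both be added. A syn hydroboration–oxidation anti to ring D gives the 2,4-cis relation but places the C3 hydroxyl trans to both aryl groups, so an oxidation and reduction at C3 would be needed to reach the all-cis series.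
- Comparison: the chosen plan sets against the catalyst-controlled C4 that its C3 oxygen is in place from the start and that C3 and C4 are set cis to C2 in one operation.

Key step: step 12

Remarks on the chemistry:
- Atoms of the upper unit carry plain numbers and atoms of the lower (catechin) unit primed numbers in the dimer (C6' and C8' are catechin C6 and C8). Monomeric catechin intermediates use ordinary chromane numbers.
- Compounds 6, 12 and 13 are taken as catalogue compounds. Compound 6 is otherwise one selective 4-O-benzylation away from 2,4-dihydroxybenzaldehyde.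
- The sense of induction in step 10 is assigned by the usual model for aryl ketones (aryl group beside the arene ligand). If the keto ester reduces with the opposite sense, the (S,S)-catalyst is used instead.
- Loss of the C8' bromine in step 12 or 13 would be harmless, since step 14 removes it.

## Route

Step 1
Reactants: 1 (+)-catechin, (2R,3S)-2-(3,4-dihydroxyphenyl)chromane-3,5,7-triol
Product: 2 tetra-O-benzylcatechin, (2R,3S)-5,7-bis(benzyloxy)-2-[3,4-bis(benzyloxy)phenyl]chroman-3-ol
Conditions: BnBr, K2CO3, DMF, 0 to 25 °C
Reagents that add atoms: benzyl bromide, BrCc1ccccc1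
Why: Williamson etherification; carbonate deprotonates only the four phenols, so the secondary C3 alcohol stays free and C2 and C3 are untouched.

Step 2
Reactants: 2 tetra-O-benzylcatechin
Product: 3 penta-O-benzylcatechin, (2R,3S)-3,5,7-tris(benzyloxy)-2-[3,4-bis(benzyloxy)phenyl]chromane
Conditions: NaH, BnBr, n-Bu4NI (cat.), DMF, 0 to 25 °C
Reagents that add atoms: benzyl bromide, BrCc1ccccc1
Why: Williamson etherification of the secondary alkoxide; with no free phenol left, base cannot open ring C, so the C2 configuration is safe.

Step 3
Reactants: 3 penta-O-benzylcatechin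
Product: 4 8-bromo-penta-O-benzylcatechin, (2R,3S)-3,5,7-tris(benzyloxy)-2-[3,4-bis(benzyloxy)phenyl]-8-bromochromane
Conditions: NBS, CH2Cl2, −78 to 0 °C
Reagents that add atoms: N-bromosuccinimide, O=C1CCC(=O)N1Br
Why: Electrophilic aromatic bromination; of the two open positions of the trioxygenated ring, C8 is the more reactive and less hindered and takes the single equivalent of bromine, which then blocks it.

Step 4
Reactants: 4 8-bromo-penta-O-benzylcatechin
Product: 5 8-bromo-6-iodo-penta-O-benzylcatechin, (2R,3S)-3,5,7-tris(benzyloxy)-2-[3,4-bis(benzyloxy)phenyl]-8-bromo-6-iodochromane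
Conditions: NIS, CF3CO2H (cat.), CH2Cl2/MeCN, 0 to 25 °C
Reagents that add atoms: N-iodosuccinimide, O=C1CCC(=O)N1I
Why: Electrophilic aromatic iodination at C6, the only free position of the trioxygenated ring, which remains far more nucleophilic than the catechol-type ring; acid activation of NIS compensates for the two flanking benzyloxy groups.

Step 5
Reactants: 6 4-(benzyloxy)-2-hydroxybenzaldehyde
Product: 7 4-(benzyloxy)-2-(methoxymethoxy)benzaldehyde
Conditions: MOMCl, i-Pr2NEt, CH2Cl2, 0 to 25 °C
Reagents that add atoms: chloromethyl methyl ether, COCCl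
Why: O-alkylation of the phenol to a methoxymethyl acetal; it masks the acidic OH during the Grignard addition and can later be removed by mild acid that leaves benzyl ethers alone.

Step 6
Reactants: 5 8-bromo-6-iodo-penta-O-benzylcatechin; 7 4-(benzyloxy)-2-(methoxymethoxy)benzaldehyde
Product: 9 [4-(benzyloxy)-2-(methoxymethoxy)phenyl](8-bromo-penta-O-benzylcatechin-6-yl)methanol (both carbinol epimers), via catechin-6-ylmagnesium chloride 8 (not isolated)
Conditions: 5, i-PrMgCl·LiCl, THF, −20 °C; then 7, −20 to 25 °C; aq. NH4Cl
Reagents that add atoms: none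
Why: Iodine–magnesium exchange is much faster at the C–I bond, assisted by two ortho oxygens, than at the C–Br bond, so the metal is placed at C6 only; Grignard 1,2-addition to aldehyde 7 then forms the future C4–C6' bond. The carbinol centre forms without control, which is immaterial because step 7 removes it.

Step 7
Reactants: 9 the benzhydrol
Product: 10 [4-(benzyloxy)-2-(methoxymethoxy)phenyl](8-bromo-penta-O-benzylcatechin-6-yl)methanone
Conditions: Dess–Martin periodinane, CH2Cl2, 25 °C
Reagents that add atoms: none
Why: Dess–Martin oxidation of a doubly benzylic secondary alcohol; the reagent is neutral, copes with hindered carbinols and leaves the aryl bromide, benzyl ethers and acetal untouched.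

Step 8
Reactants: 10 the methoxymethyl-protected benzophenone
Product: 11 [4-(benzyloxy)-2-hydroxyphenyl](8-bromo-penta-O-benzylcatechin-6-yl)methanone
Conditions: HCl (aq.), MeOH/THF, 45 °C
Reagents that add atoms: none
Why: Acid-catalysed acetal cleavage by transfer of the methoxymethyl group to methanol; aryl benzyl ethers and the flavan ring are stable to dilute acid at this temperature, and the phenol is released hydrogen-bonded to the ketone.

Step 9
Reactants: 12 4-bromo-1,2-bis(benzyloxy)benzene; 13 dibenzyl oxalate
Product: 15 benzyl 2-[3,4-bis(benzyloxy)phenyl]-2-oxoacetate, via arylmagnesium bromide 14 (not isolated)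
Conditions: 12, Mg, THF, 25 to 50 °C; then added to 13 (excess), THF, −78 °C; aq. NH4Cl
Reagents that add atoms: none
Why: Grignard mono-addition to a dialkyl oxalate; the chelated tetrahedral adduct persists at −78 °C and inverse addition to excess oxalate prevents a second addition, so the α-keto benzyl ester is released on quench.

Step 10
Reactants: 15 benzyl 2-[3,4-bis(benzyloxy)phenyl]-2-oxoacetate
Product: 16 benzyl (S)-2-[3,4-bis(benzyloxy)phenyl]-2-hydroxyacetate
Conditions: RuCl(p-cymene)[(R,R)-TsDPEN] (cat.), HCO2H/Et3N (5:2), CH2Cl2, 25 °C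
Reagents that add atoms: none
Why: Asymmetric transfer hydrogenation of an aryl α-keto ester; the ruthenium hydride delivers hydrogen to one face of the ketone with the aryl group beside the arene ligand, which with the (R,R)-ligand should give the (S)-carbinol. The benzyl ester is inert and the optical purity can be raised by crystallisation.

Step 11
Reactants: 11 the 2-hydroxybenzophenone; 16 benzyl (S)-3,4-bis(benzyloxy)mandelate
Product: 17 benzyl (R)-2-[3,4-bis(benzyloxy)phenyl]-2-[5-(benzyloxy)-2-(8-bromo-penta-O-benzylcatechin-6-carbonyl)phenoxy]acetate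
Conditions: PPh3, DIAD, toluene/THF, 0 to 25 °C
Reagents that add atoms: none
Why: Mitsunobu etherification; the phenol displaces the phosphonium-activated secondary alcohol by SN2 with inversion, so (S)-16 gives the (R)-ether that carries the C2 configuration of the target. The adjacent ester group disfavours ionisation at the benzylic carbon, and any material from the minor enantiomer of 16 becomes a separable diastereomer.

Step 12
Reactants: 17 the keto ester
Product: 18 (2R)-3,7-bis(benzyloxy)-2-[3,4-bis(benzyloxy)phenyl]-4-(8-bromo-penta-O-benzylcatechin-6-yl)-2H-chromene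
Conditions: TiCl3, Zn dust, DME, reflux (reagent pre-formed); 17 added slowly by syringe pump; aq. K2CO3 work-up
Reagents that add atoms: none
Why: Low-valent titanium, made by reducing TiCl3 with zinc, transfers electrons to the easily reduced diaryl ketone to give a titanium-bound ketyl (or dianion) whose carbon, C4, adds to the nearby benzyl ester carbonyl, C3; the titanium-bound diolate so formed is deoxygenated on titanium, leaving the C3=C4 bond with the ester benzyloxy group retained as the enol ether. The closest known reaction is the McMurry-type intramolecular keto-ester coupling that gives cyclic enol ethers and benzofurans. Ring C closes in a 6-exo-trig mode, the ester C=O lying outside the ring formed through O1 and C2. No stereocentre is created; C2 is part of neither carbonyl and the medium is not basic, so its configuration should be kept. The step needs chemoselectivity for intramolecular ketone–ester coupling over ketone dimerisation or plain reduction: dimerisation is disfavoured by the two ortho benzyloxy groups on ring D and by slow addition, and the ortho-oxygen tether holds the ester within reach of the ketyl carbon. The buffered work-up protects the acid-labile enol ether.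

Step 13
Reactants: 18 the 3-benzyloxy-2H-chromene
Product: 19 (2R,3R,4S)-3,7-bis(benzyloxy)-2-[3,4-bis(benzyloxy)phenyl]-4-(8-bromo-penta-O-benzylcatechin-6-yl)chromane (all-cis upper unit)
Conditions: [Ir(cod)(PCy3)(py)]PF6 (cat.), H2 (50 bar), CH2Cl2, 25 °C
Reagents that add atoms: none
Why: Iridium-catalysed homogeneous hydrogenation of a tetrasubstituted alkene; allylic strain with the C3 benzyloxy group forces ring B pseudo-axial, so both hydrogens add syn to the opposite face and the C3 oxygen and ring D end up cis to ring B, giving (3R,4S). The cationic iridium catalyst does not cleave benzyl ethers, so the enol ether is not unmasked to a ketone.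

Step 14
Reactants: 19 the nona-O-benzyl bromo dimer
Product: 20 (2R,3R,4S)-2-(3,4-dihydroxyphenyl)-4-[(2R,3S)-2-(3,4-dihydroxyphenyl)-3,5,7-trihydroxychroman-6-yl]chromane-3,7-diol (CNP0141631.2)
Conditions: H2 (1 atm), Pd(OH)2/C, Et3N, THF/MeOH, 25 °C
Reagents that add atoms: none
Why: Catalytic hydrogenolysis of nine benzyl ethers and of the aryl C–Br bond; Et3N takes up the HBr so that the benzylic ether bonds and the interflavan bond are not exposed to acid, and no stereocentre is involved.

## Compound list

1 | (+)-catechin, (2R,3S)-2-(3,4-dihydroxyphenyl)chromane-3,5,7-triol | O[C@H]1Cc2c(O)cc(O)cc2O[C@@H]1c1ccc(O)c(O)c1 | starting material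
2 | (2R,3S)-5,7-bis(benzyloxy)-2-[3,4-bis(benzyloxy)phenyl]chroman-3-ol | O[C@H]1Cc2c(OCc3ccccc3)cc(OCc3ccccc3)cc2O[C@@H]1c1ccc(OCc2ccccc2)c(OCc2ccccc2)c1 | intermediate
3 | (2R,3S)-3,5,7-tris(benzyloxy)-2-[3,4-bis(benzyloxy)phenyl]chromane | C(c1ccccc1)O[C@H]1Cc2c(OCc3ccccc3)cc(OCc3ccccc3)cc2O[C@@H]1c1ccc(OCc2ccccc2)c(OCc2ccccc2)c1 | intermediate
4 | (2R,3S)-3,5,7-tris(benzyloxy)-2-[3,4-bis(benzyloxy)phenyl]-8-bromochromane | c1c(OCc3ccccc3)c(Br)c2c(c1OCc1ccccc1)C[C@H](OCc1ccccc1)[C@@H](c1ccc(OCc3ccccc3)c(OCc3ccccc3)c1)O2 | intermediate
5 | (2R,3S)-3,5,7-tris(benzyloxy)-2-[3,4-bis(benzyloxy)phenyl]-8-bromo-6-iodochromane | Ic1c(OCc3ccccc3)c(Br)c2c(c1OCc1ccccc1)C[C@H](OCc1ccccc1)[C@@H](c1ccc(OCc3ccccc3)c(OCc3ccccc3)c1)O2 | intermediate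
6 | 4-(benzyloxy)-2-hydroxybenzaldehyde | O=Cc1ccc(OCc2ccccc2)cc1O | starting material
7 | 4-(benzyloxy)-2-(methoxymethoxy)benzaldehyde | O=Cc1ccc(OCc2ccccc2)cc1OCOC | intermediate
8 | [(2R,3S)-3,5,7-tris(benzyloxy)-2-[3,4-bis(benzyloxy)phenyl]-8-bromochroman-6-yl]magnesium chloride (LiCl complex) | Cl[Mg]c1c(OCc3ccccc3)c(Br)c2c(c1OCc1ccccc1)C[C@H](OCc1ccccc1)[C@@H](c1ccc(OCc3ccccc3)c(OCc3ccccc3)c1)O2 | intermediate
9 | [4-(benzyloxy)-2-(methoxymethoxy)phenyl][(2R,3S)-3,5,7-tris(benzyloxy)-2-[3,4-bis(benzyloxy)phenyl]-8-bromochroman-6-yl]methanol, carbinol centre unassigned (both epimers) | OC(c1ccc(OCc2ccccc2)cc1OCOC)c1c(OCc3ccccc3)c(Br)c2c(c1OCc1ccccc1)C[C@H](OCc1ccccc1)[C@@H](c1ccc(OCc3ccccc3)c(OCc3ccccc3)c1)O2 | intermediate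
10 | [4-(benzyloxy)-2-(methoxymethoxy)phenyl][(2R,3S)-3,5,7-tris(benzyloxy)-2-[3,4-bis(benzyloxy)phenyl]-8-bromochroman-6-yl]methanone | O=C(c1ccc(OCc2ccccc2)cc1OCOC)c1c(OCc3ccccc3)c(Br)c2c(c1OCc1ccccc1)C[C@H](OCc1ccccc1)[C@@H](c1ccc(OCc3ccccc3)c(OCc3ccccc3)c1)O2 | intermediate
11 | [4-(benzyloxy)-2-hydroxyphenyl][(2R,3S)-3,5,7-tris(benzyloxy)-2-[3,4-bis(benzyloxy)phenyl]-8-bromochroman-6-yl]methanone | O=C(c1ccc(OCc2ccccc2)cc1O)c1c(OCc3ccccc3)c(Br)c2c(c1OCc1ccccc1)C[C@H](OCc1ccccc1)[C@@H](c1ccc(OCc3ccccc3)c(OCc3ccccc3)c1)O2 | intermediate
12 | 4-bromo-1,2-bis(benzyloxy)benzene | Brc1ccc(OCc2ccccc2)c(OCc2ccccc2)c1 | starting material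
13 | dibenzyl oxalate | O=C(OCc1ccccc1)C(=O)OCc1ccccc1 | starting material
14 | [3,4-bis(benzyloxy)phenyl]magnesium bromide | Br[Mg]c1ccc(OCc2ccccc2)c(OCc2ccccc2)c1 | intermediate
15 | benzyl 2-[3,4-bis(benzyloxy)phenyl]-2-oxoacetate | O=C(C(=O)OCc1ccccc1)c1ccc(OCc2ccccc2)c(OCc2ccccc2)c1 | intermediate
16 | benzyl (S)-2-[3,4-bis(benzyloxy)phenyl]-2-hydroxyacetate | O[C@@H](c1ccc(OCc2ccccc2)c(OCc2ccccc2)c1)C(=O)OCc1ccccc1 | intermediate
17 | benzyl (R)-2-[3,4-bis(benzyloxy)phenyl]-2-[5-(benzyloxy)-2-[(2R,3S)-3,5,7-tris(benzyloxy)-2-[3,4-bis(benzyloxy)phenyl]-8-bromochromane-6-carbonyl]phenoxy]acetate | O=C(c1ccc(OCc2ccccc2)cc1O[C@H](c1ccc(OCc2ccccc2)c(OCc2ccccc2)c1)C(=O)OCc1ccccc1)c1c(OCc3ccccc3)c(Br)c2c(c1OCc1ccccc1)C[C@H](OCc1ccccc1)[C@@H](c1ccc(OCc3ccccc3)c(OCc3ccccc3)c1)O2 | intermediate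
18 | (2R)-3,7-bis(benzyloxy)-2-[3,4-bis(benzyloxy)phenyl]-4-[(2R,3S)-3,5,7-tris(benzyloxy)-2-[3,4-bis(benzyloxy)phenyl]-8-bromochroman-6-yl]-2H-chromene | C(c1ccccc1)Oc1ccc2c(c1)O[C@H](c1ccc(OCc3ccccc3)c(OCc3ccccc3)c1)C(OCc1ccccc1)=C2c1c(OCc3ccccc3)c(Br)c2c(c1OCc1ccccc1)C[C@H](OCc1ccccc1)[C@@H](c1ccc(OCc3ccccc3)c(OCc3ccccc3)c1)O2 | intermediate
19 | (2R,3R,4S)-3,7-bis(benzyloxy)-2-[3,4-bis(benzyloxy)phenyl]-4-[(2R,3S)-3,5,7-tris(benzyloxy)-2-[3,4-bis(benzyloxy)phenyl]-8-bromochroman-6-yl]chromane | C(c1ccccc1)Oc1ccc2c(c1)O[C@H](c1ccc(OCc3ccccc3)c(OCc3ccccc3)c1)[C@H](OCc1ccccc1)[C@@H]2c1c(OCc3ccccc3)c(Br)c2c(c1OCc1ccccc1)C[C@H](OCc1ccccc1)[C@@H](c1ccc(OCc3ccccc3)c(OCc3ccccc3)c1)O2 | intermediate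
20 | (2R,3R,4S)-2-(3,4-dihydroxyphenyl)-4-[(2R,3S)-2-(3,4-dihydroxyphenyl)-3,5,7-trihydroxychroman-6-yl]chromane-3,7-diol (CNP0141631.2) | Oc1ccc2c(c1)O[C@H](c1ccc(O)c(O)c1)[C@H](O)[C@@H]2c1c(O)cc2c(c1O)C[C@H](O)[C@@H](c1ccc(O)c(O)c1)O2 | target

## Step count and least certain steps

Total: 14 steps. Longest linear sequence: 11 steps (steps 1, 2, 3, 4, 6, 7, 8, 11, 12, 13, 14, from 1 to 20).

**Step 12 (key step).** The most likely failure is reduction of the ketone without C–C bond formation: the ketyl carbon is flanked by the two ortho benzyloxy groups of ring D, so its addition to the ester may be slower than further reduction to the carbinol or methylene stage. Second in line are reductive cleavage of the activated C2–O1 bond (benzylic and α to the ester) and loss of configuration at C2 on the Lewis-acidic titanium surface.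

Fallback (sets out from 5, returns at 18): the chromene is made by a polar route through the C4–C6' bond.
- Purchased (2R,3R)-fustin F1 is benzylated on its three phenols (BnBr, K2CO3, DMF) to tri-O-benzylfustin F2.
- The C3 hydroxyl is benzylated under acid catalysis (benzyl 2,2,2-trichloroacetimidate, cat. CF3SO3H) to tetra-O-benzylfustin F3.
- Grignard reagent 8, made from 5 as in step 6, is added to the C4 ketone of F3 in the presence of LaCl3·2LiCl to give the tertiary carbinol F4.
- Acid-catalysed dehydration towards C3 (pyridinium p-toluenesulfonate, toluene, molecular sieves) gives 18.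

This is the standard way from chroman-4-ones to 4-aryl-2H-chromenes. Its own weak point is enolisation and ring opening of the flavanone, which the lanthanum salt is meant to suppress.

**Step 13.** The most likely failure is lack of turnover: the ortho benzyloxy groups of the perpendicular ring D shield both faces of C3=C4, and the catalyst may deactivate before the alkene binds. Acid generated from the iridium hydride could also isomerise or hydrolyse the enol ether.

Fallback (sets out from 18, returns at 20):
- The enol ether is hydrolysed (dilute HCl, THF/H2O) to the 2,4-cis chroman-3-one F5. C4 is protonated anti to ring B, which is also the diequatorial, thermodynamically preferred arrangement.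
- The ketone is reduced with LiBH(s-Bu)3 at −78 °C from the equatorial direction to the axial, all-cis alcohol F6. This is the established way of turning catechin-type 3-ketones into 2,3-cis alcohols.
- Hydrogenolysis of F6 under the conditions of step 14 gives 20.

**Step 11.** The most likely failure is partial loss of configuration by ionisation of the oxyphosphonium intermediate at the electron-rich benzylic carbon. The hindered, hydrogen-bonded phenol may also react so slowly that alkylation of the reduced azodicarboxylate takes over.

Fallback (sets out from 15 and 11, returns at 17): the O1–C2 bond is made by carbene O–H insertion.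
- Keto ester 15 is condensed with p-toluenesulfonyl hydrazide to hydrazone F7.
- DBU converts F7 into diazo ester F8.
- Insertion of the derived metal carbene into the O–H bond of phenol 11 gives 17. Pd(PhCN)2Cl2 with a chiral spiro bis(oxazoline) ligand is used for catalyst control; Rh2(OAc)4 followed by chromatographic separation of the C2 epimers is the plain variant.

**Step 6.** The most likely failure is incomplete or unselective halogen–magnesium exchange (the C8 bromine competing), or addition of the doubly ortho-substituted Grignard reagent so slow that protonation wins.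

Fallback (sets out from 4, returns at 9): the polarity is reversed.
- Vilsmeier–Haack formylation of 4 (POCl3, DMF), directed to C6 by the C8 bromine, gives the 6-carbaldehyde F9.
- Purchased 5-(benzyloxy)-2-bromophenol F10 is converted into its methoxymethyl ether F11 (MOMCl, i-Pr2NEt).
- Bromine–lithium exchange (n-BuLi, THF, −78 °C) gives aryllithium F12, and its addition to F9 gives benzhydrol 9.

## Further compounds

F1 | step 12 | (2R,3R)-fustin, (2R,3R)-2-(3,4-dihydroxyphenyl)-3,7-dihydroxychroman-4-one (purchased) | Oc1ccc2c(c1)O[C@H](c1ccc(O)c(O)c1)[C@@H](O)C2=O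
F2 | step 12 | (2R,3R)-7-(benzyloxy)-2-[3,4-bis(benzyloxy)phenyl]-3-hydroxychroman-4-one | C(c1ccccc1)Oc1ccc2c(c1)O[C@H](c1ccc(OCc3ccccc3)c(OCc3ccccc3)c1)[C@@H](O)C2=O
F3 | step 12 | (2R,3R)-3,7-bis(benzyloxy)-2-[3,4-bis(benzyloxy)phenyl]chroman-4-one | C(c1ccccc1)Oc1ccc2c(c1)O[C@H](c1ccc(OCc3ccccc3)c(OCc3ccccc3)c1)[C@@H](OCc1ccccc1)C2=O
F4 | step 12 | (2R,3R)-3,7-bis(benzyloxy)-2-[3,4-bis(benzyloxy)phenyl]-4-[(2R,3S)-3,5,7-tris(benzyloxy)-2-[3,4-bis(benzyloxy)phenyl]-8-bromochroman-6-yl]chroman-4-ol, C4 unassigned | C(c1ccccc1)Oc1ccc2c(c1)O[C@H](c1ccc(OCc3ccccc3)c(OCc3ccccc3)c1)[C@@H](OCc1ccccc1)C2(O)c1c(OCc3ccccc3)c(Br)c2c(c1OCc1ccccc1)C[C@H](OCc1ccccc1)[C@@H](c1ccc(OCc3ccccc3)c(OCc3ccccc3)c1)O2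
F5 | step 13 | (2R,4S)-7-(benzyloxy)-2-[3,4-bis(benzyloxy)phenyl]-4-[(2R,3S)-3,5,7-tris(benzyloxy)-2-[3,4-bis(benzyloxy)phenyl]-8-bromochroman-6-yl]chroman-3-one (2,4-cis) | C(c1ccccc1)Oc1ccc2c(c1)O[C@H](c1ccc(OCc3ccccc3)c(OCc3ccccc3)c1)C(=O)[C@@H]2c1c(OCc3ccccc3)c(Br)c2c(c1OCc1ccccc1)C[C@H](OCc1ccccc1)[C@@H](c1ccc(OCc3ccccc3)c(OCc3ccccc3)c1)O2
F6 | step 13 | (2R,3R,4S)-7-(benzyloxy)-2-[3,4-bis(benzyloxy)phenyl]-4-[(2R,3S)-3,5,7-tris(benzyloxy)-2-[3,4-bis(benzyloxy)phenyl]-8-bromochroman-6-yl]chroman-3-ol (all-cis) | C(c1ccccc1)Oc1ccc2c(c1)O[C@H](c1ccc(OCc3ccccc3)c(OCc3ccccc3)c1)[C@H](O)[C@@H]2c1c(OCc3ccccc3)c(Br)c2c(c1OCc1ccccc1)C[C@H](OCc1ccccc1)[C@@H](c1ccc(OCc3ccccc3)c(OCc3ccccc3)c1)O2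
F7 | step 11 | benzyl 2-[3,4-bis(benzyloxy)phenyl]-2-[2-(p-tolylsulfonyl)hydrazinylidene]acetate | Cc1ccc(cc1)S(=O)(=O)NN=C(C(=O)OCc1ccccc1)c1ccc(OCc2ccccc2)c(OCc2ccccc2)c1
F8 | step 11 | benzyl 2-[3,4-bis(benzyloxy)phenyl]-2-diazoacetate | [N-]=[N+]=C(C(=O)OCc1ccccc1)c1ccc(OCc2ccccc2)c(OCc2ccccc2)c1
F9 | step 6 | (2R,3S)-3,5,7-tris(benzyloxy)-2-[3,4-bis(benzyloxy)phenyl]-8-bromochromane-6-carbaldehyde | O=Cc1c(OCc3ccccc3)c(Br)c2c(c1OCc1ccccc1)C[C@H](OCc1ccccc1)[C@@H](c1ccc(OCc3ccccc3)c(OCc3ccccc3)c1)O2
F10 | step 6 | 5-(benzyloxy)-2-bromophenol (purchased) | Oc1cc(OCc2ccccc2)ccc1Br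
F11 | step 6 | 4-(benzyloxy)-1-bromo-2-(methoxymethoxy)benzene | COCOc1cc(OCc2ccccc2)ccc1Br
F12 | step 6 | [4-(benzyloxy)-2-(methoxymethoxy)phenyl]lithium | [Li]c1ccc(OCc2ccccc2)cc1OCOC
A1 | alternative 1 | protected dimer with a trans-3'-(pinacolboryl) lower flavan | C(c1ccccc1)Oc1ccc2c(c1)O[C@H](c1ccc(OCc3ccccc3)c(OCc3ccccc3)c1)[C@H](OCc1ccccc1)[C@@H]2c1c(OCc3ccccc3)cc2c(c1OCc1ccccc1)C[C@H](B1OC(C)(C)C(C)(C)O1)[C@@H](c1ccc(OCc3ccccc3)c(OCc3ccccc3)c1)O2
A2 | alternative 1 | ortho-hydroxybenzyl alcohol on ring D of the protected all-cis upper unit | C(c1ccccc1)Oc1ccc2c(c1)O[C@H](c1ccc(OCc3ccccc3)c(OCc3ccccc3)c1)[C@H](OCc1ccccc1)[C@@H]2c1c(OCc2ccccc2)cc(O)c(CO)c1OCc1ccccc1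
A3 | alternative 1 | (E)-2-[3,4-bis(benzyloxy)styryl]-4,4,5,5-tetramethyl-1,3,2-dioxaborolane | CC1(C)OB(/C=C/c2ccc(OCc3ccccc3)c(OCc3ccccc3)c2)OC1(C)C
A4 | alternative 2 | all-cis dimer with free C7 hydroxyl, other oxygens benzylated, C8' bromide | Oc1ccc2c(c1)O[C@H](c1ccc(OCc3ccccc3)c(OCc3ccccc3)c1)[C@H](OCc1ccccc1)[C@@H]2c1c(OCc3ccccc3)c(Br)c2c(c1OCc1ccccc1)C[C@H](OCc1ccccc1)[C@@H](c1ccc(OCc3ccccc3)c(OCc3ccccc3)c1)O2
A5 | alternative 2 | open-chain 4-methoxycyclohexa-2,5-dienone with free C2 hydroxyl, C3 benzyl ether and the protected 8-bromocatechin-6-yl group on C4 | O[C@H](c1ccc(OCc2ccccc2)c(OCc2ccccc2)c1)[C@H](OCc1ccccc1)[C@@H](C1(OC)C=CC(=O)C=C1)c1c(OCc3ccccc3)c(Br)c2c(c1OCc1ccccc1)C[C@H](OCc1ccccc1)[C@@H](c1ccc(OCc3ccccc3)c(OCc3ccccc3)c1)O2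
A6 | alternative 3 | 7-benzyloxy-2-[3,4-bis(benzyloxy)phenyl]-4-(protected 8-bromocatechin-6-yl)-4H-chromene | C(c1ccccc1)Oc1ccc2c(c1)OC(c1ccc(OCc3ccccc3)c(OCc3ccccc3)c1)=C[C@@H]2c1c(OCc3ccccc3)c(Br)c2c(c1OCc1ccccc1)C[C@H](OCc1ccccc1)[C@@H](c1ccc(OCc3ccccc3)c(OCc3ccccc3)c1)O2
A7 | alternative 3 | (E)-1-[3,4-bis(benzyloxy)phenyl]-3-(protected 8-bromocatechin-6-yl)prop-2-en-1-one | O=C(/C=C/c1c(OCc3ccccc3)c(Br)c2c(c1OCc1ccccc1)C[C@H](OCc1ccccc1)[C@@H](c1ccc(OCc3ccccc3)c(OCc3ccccc3)c1)O2)c1ccc(OCc2ccccc2)c(OCc2ccccc2)c1
A8 | alternative 3 | [4-(benzyloxy)-2-hydroxyphenyl]boronic acid | OB(O)c1ccc(OCc2ccccc2)cc1O
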